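The numbers in the tables are simulated with constants of no real substance; scatter was added.

I began with time. Over the days of the earlier runs target climbed fast, and in elm and maple it then fell, so I wanted to know where that fall stops.

| flask | starting material | reagent | protic impurity | free catalyst | remark | time |
|---|---|---|---|---|---|---|
| ash | 0.015 M | 0.50 equiv | 9 mM | 5 mol% | run made earlier |  |
| elm | 0.022 M | 0.50 equiv | 9 mM | 5 mol% | run made earlier |  |
| maple | 0.030 M | 0.50 equiv | 9 mM | 10 mol% | run made earlier |  |
| flask | 0.030 M | 0.500 equiv | 9.00 mM | 5 mol% |  | 5.0 d |

| run | time / d | target / % |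
|---|---|---|
| ash | 0.104 | 12.4 |
| ash | 0.208 | 22.2 |
| ash | 0.333 | 27.9 |
| ash | 0.625 | 37.7 |
| ash | 1.04 | 40.5 |
| ash | 1.67 | 41.9 |
| ash | 3.00 | 43.4 |
| elm | 0.104 | 17.6 |
| elm | 0.208 | 29.3 |
| elm | 0.333 | 37.4 |
| elm | 0.625 | 45.8 |
| elm | 1.04 | 46.4 |
| elm | 1.67 | 44.6 |
| elm | 3.00 | 43.4 |
| maple | 0.104 | 37.8 |
| maple | 0.250 | 46.9 |
| maple | 0.625 | 44.8 |
| maple | 1.25 | 40.8 |
| maple | 3.00 | 34.4 |

(readings scatter by 0.5 percentage points)

- time up to 5.0 d at which target stands highest
- the amount of target, in percent of the starting material charged, at that time
- the first time at which target reaches 32%, in the same percent, in d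

My first way was a balance on the reagent, the limiting reagent at 0.500 equiv, which I took to give one target each. I supposed that the protic impurity takes one starting material each, a share of 30.0% of the charge. That leaves a surplus of 20.0% with no partner, and I supposed that it attacks target, one for one. Target should then sink to the floor, reagent share minus surplus: 30.0%, for maple and the flask alike.

My second way used the maple readings instead of the charges. Counted in fractions of the charge, target fell at 0.0640 d⁻¹ around 42.8%, then at 0.0366 d⁻¹ around 37.6%. The straight line through these reaches zero fall at 30.7%, a rough reading given a scatter of 0.5 percentage points. The two ways differ by 0.70 points, and since they come from different things, I kept the floor as my number, with the reading as a rough check on it. For the flask, I expected a peak followed by a slide toward that floor, and the amount of catalyst does not enter my reckoning of the floor.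

The forecast put the highest point at 47% at 0.55 d, and 32% at 0.16 d, since the flask should “behave like maple with time doubled”.

The flask gave 45.5% at 0.452 d, and 32% at 0.174 d, so the forecast's time was high by a factor of 1.22.

    reagent + free catalyst → catalyst intermediate A (k = 1400 M⁻¹ h⁻¹)
    starting material + catalyst intermediate A ⇌ catalyst intermediate B (K = 23.0 M⁻¹, k = 750 M⁻¹ h⁻¹)
    catalyst intermediate B → free catalyst + target (k = 7.70 h⁻¹)
    starting material + protic impurity → quenched substrate (k = 28.0 M⁻¹ h⁻¹)
    starting material + target → side product (k = 1.30 M⁻¹ h⁻¹)

Starting material's half-life by quenching alone, as charged, was 0.11 d, shorter than the 0.74 d of target by the side-product step alone, as charged, which is itself short against 5.0 d. In the flask, quenched substrate stood at 29.1% at the best time, and after 50.0 d target stood at 30.0%, against my floor of 30.0%.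

In the neighbour flask with 0.200 equiv of reagent, the surplus is 50.0% and the floor −30.0%, below nil, so target should head for nil with 30.0% of starting material left over. Computed, it peaked at 18.3%, and after 5.00 d held 3.30% target and 33% starting material.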